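Ring C is disconnected to an acyclic 3-butyryloxy-4-benzyloxy-1,4-enyne attached through its carbinol carbon to the benzylic CH2 of a protected phloroacetophenone (ring B); ring A is joined last through a methylene. In one operation a monovalent rhodium catalyst shifts the butyrate onto the alkyne, inserts CO and closes ring C, forming two ring bonds. The step exploits the oxygen pattern of ring C: the oxygen between the methyl-bearing carbon and the future butyryl carbon (the eventual OMe) arrives from CO as the only free phenol, the butyrate sits ortho to the one unsubstituted carbon for a Fries shift, and the third oxygen stays benzylated. The acetyl group of ring B travels as a silyl enol ether.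

Key step: step 10

Assumption: the enol ether of 19, 22 and 23 is drawn as the Z isomer expected from step 8; the E isomer would be carried along, because both geometries end in the same arene in step 10.

Step 1
Reactants: 1 phloroacetophenone; 2 allyl bromide
Product: 3 1-[2,6-dihydroxy-4-(prop-2-en-1-yloxy)phenyl]ethan-1-one
Conditions: allyl bromide (1.0 equiv), K2CO3 (1.0 equiv), acetone, reflux
Reagents that add atoms: allyl bromide (2), C=CCBr
Why: Williamson etherification of the most acidic hydroxyl, the para one that is not hydrogen-bonded to the ketone, should stop at the mono-ether with one equivalent of halide, and an ortho mono-ether would converge with 3 in step 2.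

Step 2
Reactants: 3 1-[2,6-dihydroxy-4-(prop-2-en-1-yloxy)phenyl]ethan-1-one
Product: 5 1-[2,4,6-trihydroxy-3-(prop-2-en-1-yl)phenyl]ethan-1-one, via allyl cyclohexadienone 4 (not isolated)
Conditions: PhNEt2, 190 °C
Reagents that add atoms: none
Why: Aromatic Claisen rearrangement moves the allyl group by a [3,3] shift to either of the two equivalent ortho carbons, and dienone 4 (racemic, transient) re-aromatises by tautomerisation.

Step 3
Reactants: 5 1-[2,4,6-trihydroxy-3-(prop-2-en-1-yl)phenyl]ethan-1-one; 6 benzyl bromide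
Product: 7 1-[2,4,6-tris(benzyloxy)-3-(prop-2-en-1-yl)phenyl]ethan-1-one
Conditions: BnBr (3.6 equiv), K2CO3, n-Bu4NI (cat.), DMF, 70 °C
Reagents that add atoms: benzyl bromide (6), BrCc1ccccc1
Why: Williamson etherification of all three phenols, with heat and a polar solvent to reach the two hydroxyls that flank the ketone.

Step 4
Reactants: 7 1-[2,4,6-tris(benzyloxy)-3-(prop-2-en-1-yl)phenyl]ethan-1-one; 8 ozone; 9 methanol
Product: 11 methyl 2-[3-acetyl-2,4,6-tris(benzyloxy)phenyl]acetate, via methoxy hydroperoxide 10 (not isolated)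
Conditions: O3 (titrated against an indicator dye), NaOH (2.5 M in MeOH), CH2Cl2, −78 °C
Reagents that add atoms: ozone (8), O=[O+][O-]; methanol (9), CO
Why: Ozonolysis in basic methanol should turn the terminal alkene directly into the methyl ester, since methanol traps the carbonyl oxide and base dehydrates methoxy hydroperoxide 10 (racemic, transient), while the acyl-deactivated, fully flanked arene reacts far more slowly than the alkene at −78 °C.

Step 5
Reactants: 11 methyl 2-[3-acetyl-2,4,6-tris(benzyloxy)phenyl]acetate; 12 tert-butyldimethylsilyl trifluoromethanesulfonate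
Product: 13 methyl 2-{2,4,6-tris(benzyloxy)-3-[1-(tert-butyldimethylsilyloxy)ethenyl]phenyl}acetate
Conditions: TBSOTf (1.2 equiv), Et3N, CH2Cl2, 0 °C
Reagents that add atoms: tert-butyldimethylsilyl trifluoromethanesulfonate (12), CC(C)(C)[Si](C)(C)OS(=O)(=O)C(F)(F)F
Why: Soft enolisation of the methyl ketone with a silyl triflate and an amine gives the silyl enol ether, which masks the acetyl group against the carbanions of steps 7 and 9, while the less Lewis-basic ester carbonyl is left alone.

Step 6
Reactants: 14 benzyl chloromethyl ether; 15 triethyl phosphite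
Product: 16 diethyl [(benzyloxy)methyl]phosphonate
Conditions: neat, 130 °C
Reagents that add atoms: triethyl phosphite (15), CCOP(OCC)OCC
Why: Michaelis–Arbuzov reaction of a reactive alpha-chloro ether with triethyl phosphite.

Step 7
Reactants: 13 methyl 2-{2,4,6-tris(benzyloxy)-3-[1-(tert-butyldimethylsilyloxy)ethenyl]phenyl}acetate; 16 diethyl [(benzyloxy)methyl]phosphonate
Product: 17 racemic diethyl (1-(benzyloxy)-2-oxo-3-{2,4,6-tris(benzyloxy)-3-[1-(tert-butyldimethylsilyloxy)ethenyl]phenyl}propyl)phosphonate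
Conditions: 16 (2.3 equiv), LiN(i-Pr)2 (2.2 equiv), THF, −78 °C; then 13, −78 → −30 °C; aq. NH4Cl
Reagents that add atoms: diethyl [(benzyloxy)methyl]phosphonate (16), CCOP(=O)(COCc1ccccc1)OCC
Why: Claisen-type acylation of the lithiated alpha-alkoxyphosphonate by the methyl ester, driven by deprotonation of the beta-ketophosphonate by the second equivalent of carbanion; the carbon next to phosphorus forms as a racemate and becomes sp2 in step 8.

Step 8
Reactants: 17 racemic diethyl (1-(benzyloxy)-2-oxo-3-{2,4,6-tris(benzyloxy)-3-[1-(tert-butyldimethylsilyloxy)ethenyl]phenyl}propyl)phosphonate; 18 acetaldehyde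
Product: 19 (Z)-3-(benzyloxy)-1-{2,4,6-tris(benzyloxy)-3-[1-(tert-butyldimethylsilyloxy)ethenyl]phenyl}pent-3-en-2-one
Conditions: MeCHO (5 equiv), LiCl, i-Pr2NEt, MeCN, 0 °C → rt
Reagents that add atoms: acetaldehyde (18), CC=O
Why: Horner–Wadsworth–Emmons olefination of the lithium-chelated ketophosphonate anion under mild amine conditions, which should favour the Z enol ether with the methyl group trans to the carbonyl group.

Step 9
Reactants: 19 (Z)-3-(benzyloxy)-1-{2,4,6-tris(benzyloxy)-3-[1-(tert-butyldimethylsilyloxy)ethenyl]phenyl}pent-3-en-2-one; 20 ethynylmagnesium bromide; 21 butyryl chloride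
Product: 23 racemic (Z)-4-(benzyloxy)-3-({2,4,6-tris(benzyloxy)-3-[1-(tert-butyldimethylsilyloxy)ethenyl]phenyl}methyl)hex-4-en-1-yn-3-yl butanoate, via magnesium alkoxide 22 (not isolated)
Conditions: HC≡CMgBr (1.5 equiv), THF, −78 → 0 °C; then PrCOCl (3 equiv), DMAP (cat.), 0 °C → rt
Reagents that add atoms: ethynylmagnesium bromide (20), C#C[Mg]Br; butyryl chloride (21), CCCC(=O)Cl
Why: 1,2-Addition of the hard alkynyl Grignard reagent to the only unmasked carbonyl group, followed by O-acylation of the tertiary magnesium alkoxide in the same flask; the carbinol carbon forms without control as a racemate and is flattened in step 10.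

Step 10
Reactants: 23 racemic (Z)-4-(benzyloxy)-3-({2,4,6-tris(benzyloxy)-3-[1-(tert-butyldimethylsilyloxy)ethenyl]phenyl}methyl)hex-4-en-1-yn-3-yl butanoate; 24 carbon monoxide
Product: 27 3-(benzyloxy)-5-hydroxy-4-methyl-2-({2,4,6-tris(benzyloxy)-3-[1-(tert-butyldimethylsilyloxy)ethenyl]phenyl}methyl)phenyl butanoate, via dienylketene 25 (not isolated), via cyclohexadienone 26 (not isolated)
Conditions: [Rh(CO)2Cl]2 (5 mol %), CO (1 atm), ClCH2CH2Cl, 60 °C
Reagents that add atoms: carbon monoxide (24), [C-]#[O+]
Why: Proposed new method: the pi-acidic monovalent rhodium centre binds the terminal alkyne of 23, the butanoate carbonyl oxygen attacks the internal alkyne carbon, and the resulting 1,2-acyloxy shift leaves a rhodium vinylcarbene at the former terminal carbon, which takes up CO to give dienylketene 25. Ring C closes by 6π electrocyclisation of 25 (the ketene carbon bonds to the methyl-bearing enol ether carbon; reductive elimination from a rhodacycle is the equivalent metal-bound path), and dienone 26 tautomerises to the phenol, so CO ends up bonded to both chain termini. The closest known reaction type is the rhodium-catalysed (5+1) carbonylative benzannulation of secondary 3-acyloxy-1,4-enynes to resorcinol monoesters; a tertiary ester and a benzyl enol ether as the alkene partner are not covered by it. No stereocentre survives, because the racemic carbinol carbon of 23 and the transient sp3 carbon of 26 both become aromatic. The step needs the 1,2-shift to win over the 1,3-shift to an allenyl ester and needs a single ring size: the unsubstituted alkyne terminus favours the 1,2-shift, the enyne connectivity allows only one six-membered closure, and the Z propenyl end keeps its methyl group on the outside of the closing triene. Ring C is thereby delivered with one free phenol (the CO oxygen), one butanoate and one benzyl ether.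

Step 11
Reactants: 27 3-(benzyloxy)-5-hydroxy-4-methyl-2-({2,4,6-tris(benzyloxy)-3-[1-(tert-butyldimethylsilyloxy)ethenyl]phenyl}methyl)phenyl butanoate; 28 iodomethane
Product: 30 2-{[3-acetyl-2,4,6-tris(benzyloxy)phenyl]methyl}-3-(benzyloxy)-5-methoxy-4-methylphenyl butanoate, via silyl enol ether methyl ether 29 (not isolated)
Conditions: MeI, K2CO3, acetone, rt; then 1 M HCl, THF, rt
Reagents that add atoms: iodomethane (28), CI
Why: Williamson O-methylation of the only free hydroxyl in the molecule, then mild acid hydrolysis of the silyl enol ether to restore the acetyl group without touching the aryl butanoate or the benzyl ethers.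

Step 12
Reactants: 30 2-{[3-acetyl-2,4,6-tris(benzyloxy)phenyl]methyl}-3-(benzyloxy)-5-methoxy-4-methylphenyl butanoate
Product: 31 2-[(3-acetyl-2,4,6-trihydroxyphenyl)methyl]-3-hydroxy-5-methoxy-4-methylphenyl butanoate
Conditions: H2 (1 atm), Pd/C, EtOAc, rt
Reagents that add atoms: none
Why: Hydrogenolysis of the four aryl benzyl ethers over palladium on carbon, under which the aryl ester, the aryl ketone and the diarylmethane should be inert.

Step 13
Reactants: 31 2-[(3-acetyl-2,4,6-trihydroxyphenyl)methyl]-3-hydroxy-5-methoxy-4-methylphenyl butanoate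
Product: 32 1-{3-[(3-acetyl-2,4,6-trihydroxyphenyl)methyl]-2,4-dihydroxy-6-methoxy-5-methylphenyl}butan-1-one
Conditions: BF3·OEt2 (5 equiv), 1,4-dioxane, 60 °C; then MeOH/H2O
Reagents that add atoms: none
Why: Fries rearrangement, in which the butanoyl group leaves the ring C oxygen as an acylium equivalent and is recaptured at the only open carbon of ring C, ortho to the freed phenol and by far the most nucleophilic site, while the open carbon of ring B is deactivated by its chelated acetyl group and the chelated ortho-hydroxy ketone is the thermodynamic sink.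

Step 14
Reactants: 33 2-methylphloroglucinol; 21 butyryl chloride
Product: 34 1-(2,4,6-trihydroxy-3-methylphenyl)butan-1-one
Conditions: PrCOCl (1.1 equiv), AlCl3 (3 equiv), PhNO2/CH2Cl2, 0 → 45 °C; aq. HCl
Reagents that add atoms: butyryl chloride (21), CCCC(=O)Cl
Why: Friedel–Crafts acylation at one of the two equivalent open carbons of the triol, after which the acyl group deactivates the ring against a second acylation.

Step 15
Reactants: 34 1-(2,4,6-trihydroxy-3-methylphenyl)butan-1-one; 35 dimethyl sulfate
Product: 36 aspidinol, 1-(2,6-dihydroxy-4-methoxy-3-methylphenyl)butan-1-one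
Conditions: Me2SO4 (1.0 equiv), K2CO3 (1.0 equiv), acetone, rt
Reagents that add atoms: dimethyl sulfate (35), COS(=O)(=O)OC
Why: Williamson O-methylation with a hard electrophile should select the para hydroxyl, the most acidic one and the only one that cannot chelate the ketone, over the two ortho hydroxyls and over C-methylation.

Step 16
Reactants: 36 aspidinol; 37 N,N-dimethylmethyleneiminium iodide
Product: 38 1-{3-[(dimethylamino)methyl]-2,6-dihydroxy-4-methoxy-5-methylphenyl}butan-1-one
Conditions: N,N-dimethylmethyleneiminium iodide (1.1 equiv), Et3N, CH2Cl2, 0 °C → rt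
Reagents that add atoms: N,N-dimethylmethyleneiminium iodide (37), C=[N+](C)C.[I-]
Why: Mannich aminomethylation with a preformed iminium salt at the single open ring carbon, without free formaldehyde that could bridge two molecules of 36.

Step 17
Reactants: 32 1-{3-[(3-acetyl-2,4,6-trihydroxyphenyl)methyl]-2,4-dihydroxy-6-methoxy-5-methylphenyl}butan-1-one; 38 1-{3-[(dimethylamino)methyl]-2,6-dihydroxy-4-methoxy-5-methylphenyl}butan-1-one
Product: 40 target CNP0184345.0, via ortho-quinone methide 39 (not isolated)
Conditions: 38 (1.2 equiv), 1,4-dioxane, 90 °C, Ar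
Reagents that add atoms: Mannich base 38, CCCC(=O)c1c(O)c(CN(C)C)c(OC)c(C)c1O
Why: Thermal loss of dimethylamine from the phenolic Mannich base gives ortho-quinone methide 39, which is captured by conjugate addition of the only open ring carbon of 32 (C-alkylation of the acylphloroglucinol, then re-aromatisation), a known way to unsymmetrical methylene-bridged phenols.

Compound list
1 | phloroacetophenone, 1-(2,4,6-trihydroxyphenyl)ethan-1-one | CC(=O)c1c(O)cc(O)cc1O | starting material
2 | allyl bromide | C=CCBr | starting material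
3 | 1-[2,6-dihydroxy-4-(prop-2-en-1-yloxy)phenyl]ethan-1-one | CC(=O)c1c(O)cc(OCC=C)cc1O | intermediate
4 | 4-acetyl-3,5-dihydroxy-6-(prop-2-en-1-yl)cyclohexa-2,4-dien-1-one (racemic) | CC(=O)C1=C(O)C(CC=C)C(=O)C=C1O | intermediate (not isolated)
5 | 1-[2,4,6-trihydroxy-3-(prop-2-en-1-yl)phenyl]ethan-1-one | CC(=O)c1c(O)cc(O)c(CC=C)c1O | intermediate
6 | benzyl bromide | BrCc1ccccc1 | starting material
7 | 1-[2,4,6-tris(benzyloxy)-3-(prop-2-en-1-yl)phenyl]ethan-1-one | CC(=O)c1c(OCc2ccccc2)cc(OCc2ccccc2)c(CC=C)c1OCc1ccccc1 | intermediate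
8 | ozone | O=[O+][O-] | starting material
9 | methanol | CO | starting material
10 | 1-[2,4,6-tris(benzyloxy)-3-(2-hydroperoxy-2-methoxyethyl)phenyl]ethan-1-one (racemic) | COC(OO)Cc1c(OCc2ccccc2)cc(OCc2ccccc2)c(C(C)=O)c1OCc1ccccc1 | intermediate (not isolated)
11 | methyl 2-[3-acetyl-2,4,6-tris(benzyloxy)phenyl]acetate | COC(=O)Cc1c(OCc2ccccc2)cc(OCc2ccccc2)c(C(C)=O)c1OCc1ccccc1 | intermediate
12 | tert-butyldimethylsilyl trifluoromethanesulfonate | CC(C)(C)[Si](C)(C)OS(=O)(=O)C(F)(F)F | starting material
13 | methyl 2-{2,4,6-tris(benzyloxy)-3-[1-(tert-butyldimethylsilyloxy)ethenyl]phenyl}acetate | COC(=O)Cc1c(OCc2ccccc2)cc(OCc2ccccc2)c(C(=C)O[Si](C)(C)C(C)(C)C)c1OCc1ccccc1 | intermediate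
14 | benzyl chloromethyl ether | ClCOCc1ccccc1 | starting material
15 | triethyl phosphite | CCOP(OCC)OCC | starting material
16 | diethyl [(benzyloxy)methyl]phosphonate | CCOP(=O)(COCc1ccccc1)OCC | intermediate
17 | diethyl (1-(benzyloxy)-2-oxo-3-{2,4,6-tris(benzyloxy)-3-[1-(tert-butyldimethylsilyloxy)ethenyl]phenyl}propyl)phosphonate (racemic) | CCOP(=O)(OCC)C(OCc1ccccc1)C(=O)Cc1c(OCc2ccccc2)cc(OCc2ccccc2)c(C(=C)O[Si](C)(C)C(C)(C)C)c1OCc1ccccc1 | intermediate
18 | acetaldehyde | CC=O | starting material
19 | (Z)-3-(benzyloxy)-1-{2,4,6-tris(benzyloxy)-3-[1-(tert-butyldimethylsilyloxy)ethenyl]phenyl}pent-3-en-2-one | C/C=C(\OCc1ccccc1)C(=O)Cc1c(OCc2ccccc2)cc(OCc2ccccc2)c(C(=C)O[Si](C)(C)C(C)(C)C)c1OCc1ccccc1 | intermediate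
20 | ethynylmagnesium bromide | C#C[Mg]Br | starting material
21 | butyryl chloride | CCCC(=O)Cl | starting material
22 | bromomagnesium (Z)-4-(benzyloxy)-3-({2,4,6-tris(benzyloxy)-3-[1-(tert-butyldimethylsilyloxy)ethenyl]phenyl}methyl)hex-4-en-1-yn-3-olate (racemic) | C#CC(O[Mg]Br)(Cc1c(OCc2ccccc2)cc(OCc2ccccc2)c(C(=C)O[Si](C)(C)C(C)(C)C)c1OCc1ccccc1)/C(OCc1ccccc1)=C/C | intermediate (not isolated)
23 | (Z)-4-(benzyloxy)-3-({2,4,6-tris(benzyloxy)-3-[1-(tert-butyldimethylsilyloxy)ethenyl]phenyl}methyl)hex-4-en-1-yn-3-yl butanoate (racemic; precursor of the key step) | C#CC(OC(=O)CCC)(Cc1c(OCc2ccccc2)cc(OCc2ccccc2)c(C(=C)O[Si](C)(C)C(C)(C)C)c1OCc1ccccc1)/C(OCc1ccccc1)=C/C | intermediate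
24 | carbon monoxide | [C-]#[O+] | starting material
25 | (3E,5Z)-5-(benzyloxy)-1-oxo-4-({2,4,6-tris(benzyloxy)-3-[1-(tert-butyldimethylsilyloxy)ethenyl]phenyl}methyl)hepta-1,3,5-trien-3-yl butanoate (dienylketene) | C/C=C(\OCc1ccccc1)/C(Cc1c(OCc2ccccc2)cc(OCc2ccccc2)c(C(=C)O[Si](C)(C)C(C)(C)C)c1OCc1ccccc1)=C(OC(=O)CCC)\C=C=O | intermediate (not isolated)
26 | 5-(benzyloxy)-4-methyl-3-oxo-6-({2,4,6-tris(benzyloxy)-3-[1-(tert-butyldimethylsilyloxy)ethenyl]phenyl}methyl)cyclohexa-1,5-dien-1-yl butanoate (racemic) | CC1C(=O)C=C(OC(=O)CCC)C(Cc2c(OCc3ccccc3)cc(OCc3ccccc3)c(C(=C)O[Si](C)(C)C(C)(C)C)c2OCc2ccccc2)=C1OCc1ccccc1 | intermediate (not isolated)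
27 | 3-(benzyloxy)-5-hydroxy-4-methyl-2-({2,4,6-tris(benzyloxy)-3-[1-(tert-butyldimethylsilyloxy)ethenyl]phenyl}methyl)phenyl butanoate (product of the key step) | CCCC(=O)Oc1cc(O)c(C)c(OCc2ccccc2)c1Cc1c(OCc2ccccc2)cc(OCc2ccccc2)c(C(=C)O[Si](C)(C)C(C)(C)C)c1OCc1ccccc1 | intermediate
28 | iodomethane | CI | starting material
29 | 3-(benzyloxy)-5-methoxy-4-methyl-2-({2,4,6-tris(benzyloxy)-3-[1-(tert-butyldimethylsilyloxy)ethenyl]phenyl}methyl)phenyl butanoate | CCCC(=O)Oc1cc(OC)c(C)c(OCc2ccccc2)c1Cc1c(OCc2ccccc2)cc(OCc2ccccc2)c(C(=C)O[Si](C)(C)C(C)(C)C)c1OCc1ccccc1 | intermediate (not isolated)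
30 | 2-{[3-acetyl-2,4,6-tris(benzyloxy)phenyl]methyl}-3-(benzyloxy)-5-methoxy-4-methylphenyl butanoate | CCCC(=O)Oc1cc(OC)c(C)c(OCc2ccccc2)c1Cc1c(OCc2ccccc2)cc(OCc2ccccc2)c(C(C)=O)c1OCc1ccccc1 | intermediate
31 | 2-[(3-acetyl-2,4,6-trihydroxyphenyl)methyl]-3-hydroxy-5-methoxy-4-methylphenyl butanoate | CCCC(=O)Oc1cc(OC)c(C)c(O)c1Cc1c(O)cc(O)c(C(C)=O)c1O | intermediate
32 | 1-{3-[(3-acetyl-2,4,6-trihydroxyphenyl)methyl]-2,4-dihydroxy-6-methoxy-5-methylphenyl}butan-1-one | CCCC(=O)c1c(O)c(Cc2c(O)cc(O)c(C(C)=O)c2O)c(O)c(C)c1OC | intermediate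
33 | 2-methylphloroglucinol, 2-methylbenzene-1,3,5-triol | Cc1c(O)cc(O)cc1O | starting material
34 | 1-(2,4,6-trihydroxy-3-methylphenyl)butan-1-one | CCCC(=O)c1c(O)cc(O)c(C)c1O | intermediate
35 | dimethyl sulfate | COS(=O)(=O)OC | starting material
36 | aspidinol, 1-(2,6-dihydroxy-4-methoxy-3-methylphenyl)butan-1-one | CCCC(=O)c1c(O)cc(OC)c(C)c1O | intermediate
37 | N,N-dimethylmethyleneiminium iodide | C=[N+](C)C.[I-] | starting material
38 | 1-{3-[(dimethylamino)methyl]-2,6-dihydroxy-4-methoxy-5-methylphenyl}butan-1-one | CCCC(=O)c1c(O)c(CN(C)C)c(OC)c(C)c1O | intermediate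
39 | 2-butanoyl-3-hydroxy-5-methoxy-4-methyl-6-methylidenecyclohexa-2,4-dien-1-one | CCCC(=O)C1=C(O)C(C)=C(OC)C(=C)C1=O | intermediate (not isolated)
40 | CNP0184345.0, 1-[3-({3-acetyl-5-[(3-butanoyl-2,6-dihydroxy-4-methoxy-5-methylphenyl)methyl]-2,4,6-trihydroxyphenyl}methyl)-2,6-dihydroxy-4-methoxy-5-methylphenyl]butan-1-one (no stereocentre) | CCCC(=O)c1c(O)c(C)c(OC)c(Cc2c(O)c(Cc3c(O)c(C)c(OC)c(C(=O)CCC)c3O)c(O)c(C(C)=O)c2O)c1O | target

Total step count: 17. Longest linear sequence: 13 steps (steps 1–5, 7–13 and 17). Step 6 and steps 14–16 are side branches.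

Steps most likely to fail

Step 10. The acyloxy group may shift 1,3 to give an allenyl ester in place of the carbene. The tertiary, doubly activated ester may also ionise, or the enol ether may be lost before carbonylation. The fallback uses only known chemistry and takes ring C from the aromatic pool; it sets out from 34 and 1 and comes back to the route at 32. Compound 34 is benzylated with two equivalents of benzyl bromide (K2CO3, acetone) at its two more accessible hydroxyls to give 1-[4,6-bis(benzyloxy)-2-hydroxy-3-methylphenyl]butan-1-one F1. The remaining chelated hydroxyl, wedged between the methyl and butanoyl carbons, is then methylated under forcing conditions (Me2SO4, K2CO3, acetone, reflux) to 1-[4,6-bis(benzyloxy)-2-methoxy-3-methylphenyl]butan-1-one F2. Hydrogenolysis (H2, Pd/C) should give 1-(4,6-dihydroxy-2-methoxy-3-methylphenyl)butan-1-one F3, and aminomethylation as in step 16 should give 1-{3-[(dimethylamino)methyl]-2,4-dihydroxy-6-methoxy-5-methylphenyl}butan-1-one F4. Heating F4 with an excess of phloroacetophenone 1 in dioxane should then give 32 through 4-butanoyl-3-hydroxy-5-methoxy-6-methyl-2-methylidenecyclohexa-3,5-dien-1-one F5.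

Step 13. The acyl group may be transferred between molecules to a phenolic oxygen or to the open carbon of ring B, and the acid may cleave the methylene bridge. The fallback replaces the acyl shift by a ring-selective acylation; it sets out from 31 and comes back at 32. The butanoate of 31 is removed by methanolysis (K2CO3, degassed MeOH, 0 °C) to give 1-{3-[(2,6-dihydroxy-4-methoxy-3-methylphenyl)methyl]-2,4,6-trihydroxyphenyl}ethan-1-one F6. A Hoesch acylation with butyronitrile (ZnCl2, HCl gas, Et2O, 0 °C) should then attack only the non-acylated ring C, since the nitrilium electrophile needs a phloroglucinol-type ring without an acyl group. The resulting 1-{3-[(3-acetyl-2,4,6-trihydroxyphenyl)methyl]-2,4-dihydroxy-6-methoxy-5-methylphenyl}butan-1-iminium chloride F7 is hydrolysed in warm water to 32.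

Step 17. At 90 °C the quinone methide may form reversibly from the product as well, which would scramble the methylene bridges and give symmetrical dimers. The fallback is the cold alkaline formaldehyde condensation; it sets out from 32 and 36 and ends at the target 40. An excess of aspidinol 36 is hydroxymethylated in the flask with aqueous formaldehyde in dilute NaOH at 0 °C to 1-[2,6-dihydroxy-3-(hydroxymethyl)-4-methoxy-5-methylphenyl]butan-1-one F8, and 32 is added. F8 should lose water to the same quinone methide 39 at low temperature, and 32 traps it to give 40; the symmetrical methylene-bridged dimer of 36 is removed by chromatography.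

Further compounds
F1 | step 10 | 1-[4,6-bis(benzyloxy)-2-hydroxy-3-methylphenyl]butan-1-one | CCCC(=O)c1c(OCc2ccccc2)cc(OCc2ccccc2)c(C)c1O
F2 | step 10 | 1-[4,6-bis(benzyloxy)-2-methoxy-3-methylphenyl]butan-1-one | CCCC(=O)c1c(OCc2ccccc2)cc(OCc2ccccc2)c(C)c1OC
F3 | step 10 | 1-(4,6-dihydroxy-2-methoxy-3-methylphenyl)butan-1-one | CCCC(=O)c1c(O)cc(O)c(C)c1OC
F4 | step 10 | 1-{3-[(dimethylamino)methyl]-2,4-dihydroxy-6-methoxy-5-methylphenyl}butan-1-one | CCCC(=O)c1c(O)c(CN(C)C)c(O)c(C)c1OC
F5 | step 10 | 4-butanoyl-3-hydroxy-5-methoxy-6-methyl-2-methylidenecyclohexa-3,5-dien-1-one | CCCC(=O)C1=C(O)C(=C)C(=O)C(C)=C1OC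
F6 | step 13 | 1-{3-[(2,6-dihydroxy-4-methoxy-3-methylphenyl)methyl]-2,4,6-trihydroxyphenyl}ethan-1-one | COc1cc(O)c(Cc2c(O)cc(O)c(C(C)=O)c2O)c(O)c1C
F7 | step 13 | 1-{3-[(3-acetyl-2,4,6-trihydroxyphenyl)methyl]-2,4-dihydroxy-6-methoxy-5-methylphenyl}butan-1-iminium chloride | CCCC(=[NH2+])c1c(O)c(Cc2c(O)cc(O)c(C(C)=O)c2O)c(O)c(C)c1OC.[Cl-]
F8 | step 17 | 1-[2,6-dihydroxy-3-(hydroxymethyl)-4-methoxy-5-methylphenyl]butan-1-one | CCCC(=O)c1c(O)c(CO)c(OC)c(C)c1O
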